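**Remark on the chemistry (assumption):** commercial aleuritic acid from shellac is taken to be the threo diastereomer, (9R*,10R*)-9,10,16-trihydroxyhexadecanoic acid. The syn-elimination in step 1 needs this diastereomer to give the E-alkene.

## The problem

The target (19) is an unbranched fourteen-carbon tether. It carries a 3-hydroxy-5-methoxyphenyl ring (ring A) at one end and a 3,5-dihydroxyphenyl ring (ring B) at the other. Its only stereochemical element is the E double bond, which lies off-centre: seven methylenes separate it from ring A and five from ring B. Nothing nearby can direct the geometry, so it has to come from a stereospecific event and not from the kinetic preference of an olefination. The two rings differ by a single O-methyl group, and no late reagent can tell four phenolic oxygens on two remote rings apart. Each ring must therefore arrive already differentiated and at the correct end of the unsymmetrical chain. The free phenols sit on electron-rich rings that are prone to oxidation and electrophilic attack, and the isolated alkene rules out hydrogenolysis and is at risk from thiyl radicals, metal hydrides and hot acid.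

The feature that opens the problem is the attachment of the rings. Each ring is bonded, through a ring carbon flanked by two C–H positions, to a primary sp3 carbon at a chain terminus. That is the bond formed when a primary alkyl radical, released by decarboxylation of an acid one carbon longer, is captured by an aryl–metal species. Lengthened by one carbon at each end, the tether is a C16 chain with CO2H beyond the seven-methylene arm, CH2OH beyond the five-methylene arm and the alkene at C9=C10. This is the skeleton of threo-aleuritic acid (1), whose 9,10-diol is a masked, stereodefined E-alkene. Chain positions are numbered throughout as in 1: ring A ends on C2, ring B on C15, and C1 and C16 are excised.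

## Retrosynthesis

**19 from 18.** The three phenolic O–H bonds are traced back to methoxymethyl ethers in 18. Acetal protection is preferred to benzyl ethers (hydrogenolysis would reduce C9=C10) and to silyl ethers (aryl silyl ethers would not survive the saponification on the way). The forward reaction must cleave three acetals without touching the aryl methyl ether or the alkene and without letting the released methoxymethyl cation attack the rings.

**18 from 12 and 14.** The cut is the C2–C(aryl) bond of ring A, not the alkene. Cutting at C9=C10 would leave two long arylalkyl halves to be built carbon by carbon and a geometry to be controlled. Cutting at the ring leaves acid 12, which carries one extra carbon (C1) that departs as carbon dioxide, and aryl bromide 14. Bromide 14 is made in one step from phenol 13 and brings ring A with its methyl ether already in place. The forward reaction is a decarboxylative arylation through N-acyloxyphthalimide 15 and arylzinc chloride 17. The radical at C2 is far from the alkene, so only ordinary cross-coupling demands apply.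

**12 from 11.** Only the ester C–O bond is changed. The ethyl ester in 11 keeps C1 silent while the other terminus reacts, and simple hydrolysis then exposes the second acid.

**11 from 5 and 7 (key disconnection).** The cut is the C15–C(aryl) bond of ring B. The precursor 5 is a purely aliphatic half-ester in which C16 is the only free acid. The partner 7 is the bis-acetal of commercial diol 6 and reacts through Grignard reagent 9 and arylzinc chloride 10. The product has a complete ring B on the five-methylene arm, while the precursor is two steps from a commodity acid. The forward reaction must capture the C15 radical released from N-acyloxyphthalimide 8 faster than it closes onto C10, and the arylzinc must ignore the ethyl ester.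

**5 from 4.** Carbon C16 is taken back from the acid to the primary alcohol level. Doing this oxidation on 4 means no electron-rich arene is present when the oxidant is used.

**4 from 1.** The C9=C10 π bond is traced back to the two C–O bonds of the threo-diol of 1, through cyclic orthoformate 2 and its fragmentation product 3. This syn-elimination is stereospecific, so threo gives E with no isomer problem. The same operation esterifies C1, so the two termini of 1 (acid and primary alcohol) emerge differentiated as ester and alcohol. Starting material 1 already holds all fourteen tether carbons, the position and latent geometry of the alkene, and two different ends.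

## Roads not taken

**Alternative 1:** the most obvious cut is the C9=C10 double bond itself. The forward key step would be a Julia–Kocienski olefination of aldehyde A1 with the metalated phenyltetrazolyl sulfone A2, giving 18 directly. Two unbranched alkyl partners give an E-enriched mixture, not a single isomer, and E/Z isomers of a remote 1,2-dialkyl alkene are very hard to separate. A1 and A2 would each need several homologation steps from an aryl building block. The chosen plan takes the geometry from a stereospecific elimination and buys the chain intact.

**Alternative 2:** cut the two C(sp)–C(sp3) bonds around an alkyne at C9–C10. Terminal alkyne A3 would be alkylated with primary bromide A4 to give internal alkyne A5, and a dissolving-metal reduction would give 18. The trans geometry would be secure. However, A3 and A4 again have to be assembled from aryl precursors over many steps, acetylide alkylation with an unactivated bromide competes with elimination, and three aryl acetals and a methyl ether must face solvated electrons. The chosen plan is shorter and avoids reducing conditions.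

**Alternative 3:** keep C1 as a ring carbon and build ring A on the chain as a partly saturated ring that is aromatised late. Aldehyde A6 (from 11) would be taken through Wittig acetonylation and a malonate Michael–Claisen annulation with decarboxylation to cyclohexane-1,3-dione A7. O-methylation would give a single vinylogous ester A8, because the dione is symmetric, and dehydrogenation would give the 3-methoxyphenol. The mono-methyl ether would arise without any differentiation problem. The cost is about five steps for a ring that the chosen plan installs in one, and the final dehydrogenation would have to spare C9=C10 from addition or migration.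

Key step: step 4

## Route

Step 1
Reactants: 1 threo-aleuritic acid [rac-(9R,10R)-9,10,16-trihydroxyhexadecanoic acid]
Product: 4 ethyl (E)-16-hydroxyhexadec-9-enoate, via cyclic orthoformate 2 (not isolated), via diethoxymethyl ether 3 (not isolated)
Conditions: HC(OEt)3 (excess), PhCO2H (cat.), 140 °C then 190 °C; then EtOH, aq. HCl (cat.), 60 °C
Reagents that add atoms: triethyl orthoformate CCOC(OCC)OCC
Why: Eastwood olefination: the orthoformate esterifies C1, caps the C16 hydroxyl and converts the threo-diol into 2-ethoxy-1,3-dioxolane 2, which on acid-catalysed heating loses ethanol and carbon dioxide in a suprafacial fragmentation, so the (9R*,10R*) configuration becomes the E geometry of C9=C10 in 3. Acidic ethanolysis then frees the C16 hydroxyl and leaves the ethyl ester.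

Step 2
Reactants: 4 ethyl (E)-16-hydroxyhexadec-9-enoate
Product: 5 (E)-16-ethoxy-16-oxohexadec-7-enoic acid
Conditions: TEMPO (20 mol %), PhI(OAc)2 (2.2 equiv), MeCN/H2O 1:1, rt
Reagents that add atoms: water O
Why: Oxoammonium-mediated oxidation of the primary alcohol through the aldehyde hydrate to the acid; the isolated alkene and the ethyl ester are inert to this oxidant and no arene is present yet.

Step 3
Reactants: 6 5-bromobenzene-1,3-diol
Product: 7 1-bromo-3,5-bis(methoxymethoxy)benzene
Conditions: NaH (2.4 equiv), DMF, 0 °C; MOMCl (2.4 equiv), 0 °C to rt
Reagents that add atoms: chloromethyl methyl ether COCCl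
Why: Williamson-type O-alkylation of both phenoxides; the acetals survive Grignard formation, arylzinc coupling and saponification and leave under acid that spares the methyl ether and the alkene.

Step 4
Reactants: 5 (E)-16-ethoxy-16-oxohexadec-7-enoic acid; 7 1-bromo-3,5-bis(methoxymethoxy)benzene
Product: 11 ethyl (E)-15-[3,5-bis(methoxymethoxy)phenyl]pentadec-9-enoate, via NHP ester 8 (not isolated), via arylmagnesium bromide 9 (not isolated), via arylzinc chloride 10 (not isolated)
Conditions: 5, N-hydroxyphthalimide, DIC, DMAP (cat.), CH2Cl2, rt, solvent switch; then 10 (2.5 equiv) [from 7: Mg, LiCl, THF; ZnCl2], Fe(acac)3 (20 mol %), 1,2-bis(diphenylphosphino)benzene (24 mol %), THF/toluene, rt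
Reagents that add atoms: none
Why: Decarboxylative Negishi-type arylation of a redox-active ester: carbodiimide coupling gives N-acyloxyphthalimide 8, and magnesium insertion into 7 followed by transmetalation gives arylzinc 10. A low-valent aryl-iron species formed from Fe(acac)3, the bisphosphine and 10 transfers one electron to the phthalimide of 8; N–O cleavage and loss of carbon dioxide release the primary radical at C15. The radical is captured at iron and C(sp3)–C(aryl) reductive elimination joins C15 to the ring B carbon that bore bromine, so C16 is replaced by the ring. The closest known reaction type is the iron- or nickel-catalysed coupling of N-acyloxyphthalimides of primary and secondary acids with arylzinc reagents. No ring is closed and no stereocentre is created; the E geometry of C9=C10 is not at stake because the radical is four methylenes away and never allylic. The selectivity needed is capture of the radical by the metal before 6-exo closure onto C10, which the intrinsically slow closure of a hept-6-enyl radical onto a 1,2-dialkyl alkene and a high catalyst loading should secure. Chemoselectivity between the chain termini comes from the substrate: only C16 is activated, while C1 is an ethyl ester that arylzinc chlorides do not attack. The aryl partner has C–H at both ortho positions, which favours transmetalation and reductive elimination.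

Step 5
Reactants: 11 ethyl (E)-15-[3,5-bis(methoxymethoxy)phenyl]pentadec-9-enoate
Product: 12 (E)-15-[3,5-bis(methoxymethoxy)phenyl]pentadec-9-enoic acid
Conditions: LiOH, THF/MeOH/H2O, rt; then 1 M HCl to pH 4, 0 °C
Reagents that add atoms: lithium hydroxide [Li+].[OH-]
Why: Saponification of the ethyl ester by acyl–oxygen cleavage; the aryl acetals and the alkene are stable to hydroxide and to brief cold acidification.

Step 6
Reactants: 13 3-bromo-5-methoxyphenol
Product: 14 1-bromo-3-methoxy-5-(methoxymethoxy)benzene
Conditions: NaH (1.2 equiv), DMF, 0 °C; MOMCl (1.2 equiv), 0 °C to rt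
Reagents that add atoms: chloromethyl methyl ether COCCl
Why: Williamson-type O-alkylation of the single phenoxide; the methyl ether that distinguishes ring A is bought in place and stays untouched.

Step 7
Reactants: 12 (E)-15-[3,5-bis(methoxymethoxy)phenyl]pentadec-9-enoic acid; 14 1-bromo-3-methoxy-5-(methoxymethoxy)benzene
Product: 18 1-[(E)-14-[3-methoxy-5-(methoxymethoxy)phenyl]tetradec-6-en-1-yl]-3,5-bis(methoxymethoxy)benzene, via NHP ester 15 (not isolated), via arylmagnesium bromide 16 (not isolated), via arylzinc chloride 17 (not isolated)
Conditions: 12, N-hydroxyphthalimide, DIC, DMAP (cat.), CH2Cl2, rt, solvent switch; then 17 (2.5 equiv) [from 14: Mg, LiCl, THF; ZnCl2], Fe(acac)3 (20 mol %), 1,2-bis(diphenylphosphino)benzene (24 mol %), THF/toluene, rt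
Reagents that add atoms: none
Why: The same iron-catalysed decarboxylative arylation as in step 4, now replacing C1 by ring A on the seven-methylene arm. The radical at C2 is six methylenes from C9=C10, so no ring closure can compete and the alkene geometry is untouched.

Step 8
Reactants: 18 1-[(E)-14-[3-methoxy-5-(methoxymethoxy)phenyl]tetradec-6-en-1-yl]-3,5-bis(methoxymethoxy)benzene
Product: 19 5-[(E)-14-(3-hydroxy-5-methoxyphenyl)tetradec-6-en-1-yl]benzene-1,3-diol
Conditions: 3 M HCl (aq.), MeOH, 50 °C
Reagents that add atoms: none
Why: Acid-catalysed cleavage of the three aryl acetals; methanol should trap the methoxymethyl cation as dimethoxymethane so that it does not alkylate the electron-rich rings, and the aryl methyl ether and the E-alkene are stable to dilute acid at this temperature.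

## Compound list

1 | threo-aleuritic acid, rac-(9R,10R)-9,10,16-trihydroxyhexadecanoic acid | OCCCCCC[C@@H](O)[C@H](O)CCCCCCCC(=O)O | starting material
2 | ethyl 8-[(4R*,5R*)-5-[6-(diethoxymethoxy)hexyl]-2-ethoxy-1,3-dioxolan-4-yl]octanoate (cyclic orthoformate, C2 epimers) | CCOC(=O)CCCCCCC[C@H]1OC(OCC)O[C@@H]1CCCCCCOC(OCC)OCC | intermediate
3 | ethyl (E)-16-(diethoxymethoxy)hexadec-9-enoate | CCOC(=O)CCCCCCC/C=C/CCCCCCOC(OCC)OCC | intermediate
4 | ethyl (E)-16-hydroxyhexadec-9-enoate | CCOC(=O)CCCCCCC/C=C/CCCCCCO | intermediate
5 | (E)-16-ethoxy-16-oxohexadec-7-enoic acid | CCOC(=O)CCCCCCC/C=C/CCCCCC(=O)O | intermediate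
6 | 5-bromobenzene-1,3-diol | Oc1cc(O)cc(Br)c1 | starting material
7 | 1-bromo-3,5-bis(methoxymethoxy)benzene | COCOc1cc(Br)cc(OCOC)c1 | intermediate
8 | 1-(1,3-dioxoisoindolin-2-yl) 16-ethyl (E)-hexadec-7-enedioate | CCOC(=O)CCCCCCC/C=C/CCCCCC(=O)ON1C(=O)c2ccccc2C1=O | intermediate
9 | [3,5-bis(methoxymethoxy)phenyl]magnesium bromide | COCOc1cc([Mg]Br)cc(OCOC)c1 | intermediate
10 | [3,5-bis(methoxymethoxy)phenyl]zinc chloride | COCOc1cc([Zn]Cl)cc(OCOC)c1 | intermediate
11 | ethyl (E)-15-[3,5-bis(methoxymethoxy)phenyl]pentadec-9-enoate | CCOC(=O)CCCCCCC/C=C/CCCCCc1cc(OCOC)cc(OCOC)c1 | intermediate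
12 | (E)-15-[3,5-bis(methoxymethoxy)phenyl]pentadec-9-enoic acid | OC(=O)CCCCCCC/C=C/CCCCCc1cc(OCOC)cc(OCOC)c1 | intermediate
13 | 3-bromo-5-methoxyphenol | COc1cc(O)cc(Br)c1 | starting material
14 | 1-bromo-3-methoxy-5-(methoxymethoxy)benzene | COCOc1cc(Br)cc(OC)c1 | intermediate
15 | 1,3-dioxoisoindolin-2-yl (E)-15-[3,5-bis(methoxymethoxy)phenyl]pentadec-9-enoate | O=C(CCCCCCC/C=C/CCCCCc1cc(OCOC)cc(OCOC)c1)ON1C(=O)c2ccccc2C1=O | intermediate
16 | [3-methoxy-5-(methoxymethoxy)phenyl]magnesium bromide | COCOc1cc([Mg]Br)cc(OC)c1 | intermediate
17 | [3-methoxy-5-(methoxymethoxy)phenyl]zinc chloride | COCOc1cc([Zn]Cl)cc(OC)c1 | intermediate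
18 | 1-[(E)-14-[3-methoxy-5-(methoxymethoxy)phenyl]tetradec-6-en-1-yl]-3,5-bis(methoxymethoxy)benzene | COCOc1cc(OC)cc(CCCCCCC/C=C/CCCCCc2cc(OCOC)cc(OCOC)c2)c1 | intermediate
19 | 5-[(E)-14-(3-hydroxy-5-methoxyphenyl)tetradec-6-en-1-yl]benzene-1,3-diol | COc1cc(O)cc(CCCCCCC/C=C/CCCCCc2cc(O)cc(O)c2)c1 | target

## Step count and least certain steps

Total steps: 8. Longest linear sequence: 6 (steps 1, 2, 4, 5, 7, 8); steps 3 and 6 prepare the two aryl bromides.

**Step 4 (key step).** The C15 radical may close onto C10 (6-exo) before the metal captures it. It may also be lost by hydrogen abstraction or, after capture, by β-hydride elimination, and the arylzinc may be consumed by homocoupling. The fallback separates decarboxylation from C–C bond formation and makes the chain the two-electron nucleophile. Setting out from 5, the acid would be condensed with N-hydroxypyridine-2-thione (DCC, CH2Cl2, dark) to the thiohydroxamate ester F1. Visible-light irradiation with iodoform would effect a Barton decarboxylative iodination, in which iodine-atom transfer is far faster than ring closure, to give ethyl (E)-15-iodopentadec-9-enoate F2. Zinc insertion (Zn dust, LiCl, THF) would give the alkylzinc iodide F3. A Negishi coupling with 7 (Pd(OAc)2, SPhos, THF) would then return to the route at 11.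

**Step 7.** No cyclisation threatens here, but the primary radical may be reduced or eliminated before aryl transfer, and the less symmetrical arylzinc 17 may be consumed by homocoupling or protonation. The fallback sets out from 12 by way of its NHP ester 15. Copper-catalysed decarboxylative borylation (Cu(acac)2, bis(pinacolato)diboron, LiOH·H2O, MgCl2, dioxane/DMF) would give the pinacol boronate F4. A B-alkyl Suzuki–Miyaura coupling with 14 (Pd(OAc)2, RuPhos, K2CO3, toluene/H2O, 80 °C) would return to the route at 18.

**Step 1.** The dioxolanylium intermediate may be opened by carboxylate instead of fragmenting, intermolecular transesterification may set in at 190 °C, and formyl residues on the C16 oxygen may be cleaved incompletely. The fallback is a Corey–Winter olefination at lower temperature and without acid. Setting out from 1, Fischer esterification (EtOH, H2SO4 cat.) would give ethyl aleuritate F5. Selective silylation of the primary hydroxyl (TBDPSCl, imidazole, DMF, 0 °C) would give the silyl ether F6. 1,1'-Thiocarbonyldiimidazole (toluene, 80 °C) would give the cyclic thionocarbonate F7. Heating with P(OMe)3 would effect the syn-elimination to the E-alkene silyl ether F8, and Bu4NF in THF would return to the route at 4.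

## Further compounds

F1 | step 4 | ethyl (E)-16-oxo-16-[(2-thioxopyridin-1(2H)-yl)oxy]hexadec-9-enoate | CCOC(=O)CCCCCCC/C=C/CCCCCC(=O)On1ccccc1=S
F2 | step 4 | ethyl (E)-15-iodopentadec-9-enoate | CCOC(=O)CCCCCCC/C=C/CCCCCI
F3 | step 4 | [(E)-15-ethoxy-15-oxopentadec-6-en-1-yl]zinc iodide | CCOC(=O)CCCCCCC/C=C/CCCCC[Zn]I
F4 | step 7 | 2-[(E)-14-[3,5-bis(methoxymethoxy)phenyl]tetradec-8-en-1-yl]-4,4,5,5-tetramethyl-1,3,2-dioxaborolane | CC1(C)OB(CCCCCCC/C=C/CCCCCc2cc(OCOC)cc(OCOC)c2)OC1(C)C
F5 | step 1 | ethyl rac-(9R,10R)-9,10,16-trihydroxyhexadecanoate | CCOC(=O)CCCCCCC[C@@H](O)[C@H](O)CCCCCCO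
F6 | step 1 | ethyl rac-(9R,10R)-16-[(tert-butyldiphenylsilyl)oxy]-9,10-dihydroxyhexadecanoate | CCOC(=O)CCCCCCC[C@@H](O)[C@H](O)CCCCCCO[Si](c1ccccc1)(c1ccccc1)C(C)(C)C
F7 | step 1 | ethyl 8-[(4R*,5R*)-5-[6-[(tert-butyldiphenylsilyl)oxy]hexyl]-2-thioxo-1,3-dioxolan-4-yl]octanoate | CCOC(=O)CCCCCCC[C@H]1OC(=S)O[C@@H]1CCCCCCO[Si](c1ccccc1)(c1ccccc1)C(C)(C)C
F8 | step 1 | ethyl (E)-16-[(tert-butyldiphenylsilyl)oxy]hexadec-9-enoate | CCOC(=O)CCCCCCC/C=C/CCCCCCO[Si](c1ccccc1)(c1ccccc1)C(C)(C)C
A1 | alternative 1 | 8-[3-methoxy-5-(methoxymethoxy)phenyl]octanal | O=CCCCCCCCc1cc(OC)cc(OCOC)c1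
A2 | alternative 1 | 5-[[6-[3,5-bis(methoxymethoxy)phenyl]hexyl]sulfonyl]-1-phenyl-1H-tetrazole | COCOc1cc(CCCCCCS(=O)(=O)c2nnnn2-c2ccccc2)cc(OCOC)c1
A3 | alternative 2 | 1-methoxy-3-(methoxymethoxy)-5-(non-8-yn-1-yl)benzene | C#CCCCCCCCc1cc(OC)cc(OCOC)c1
A4 | alternative 2 | 1-(5-bromopentyl)-3,5-bis(methoxymethoxy)benzene | BrCCCCCc1cc(OCOC)cc(OCOC)c1
A5 | alternative 2 | 1-[14-[3-methoxy-5-(methoxymethoxy)phenyl]tetradec-6-yn-1-yl]-3,5-bis(methoxymethoxy)benzene | COCOc1cc(OC)cc(CCCCCCCC#CCCCCCc2cc(OCOC)cc(OCOC)c2)c1
A6 | alternative 3 | (E)-15-[3,5-bis(methoxymethoxy)phenyl]pentadec-9-enal | O=CCCCCCCC/C=C/CCCCCc1cc(OCOC)cc(OCOC)c1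
A7 | alternative 3 | 5-[(E)-14-[3,5-bis(methoxymethoxy)phenyl]tetradec-8-en-1-yl]cyclohexane-1,3-dione | O=C1CC(CCCCCCC/C=C/CCCCCc2cc(OCOC)cc(OCOC)c2)CC(=O)C1
A8 | alternative 3 | 5-[(E)-14-[3,5-bis(methoxymethoxy)phenyl]tetradec-8-en-1-yl]-3-methoxycyclohex-2-en-1-one | COC1=CC(=O)CC(CCCCCCC/C=C/CCCCCc2cc(OCOC)cc(OCOC)c2)C1
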